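The flavone is disconnected across ring C at O1–C8a, C4–C4a and O1–C2, giving a ring A aryne and a three-carbon acid that carries ring B. The feature exploited is the substitution of ring A: O1 on C8a, the C4 carbonyl on the neighbouring C4a, and the C5 oxygen flanking C4a, exactly the array a 3-alkoxybenzyne installs. A single fluoride-triggered operation generates the aryne, inserts it into the carboxyl C–O bond and closes the pyranone by oxa-Michael addition. Its precursors are a 2-silylaryl triflate with two benzyl ethers and a tetramethoxyphenylpropiolic acid; hydrogenolysis then releases the 5- and 7-hydroxyl groups.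

Key step: step 6

Remark: an aryl iodide, not a bromide, is chosen as the coupling partner for propiolic acid because it should couple near room temperature, below the onset of decarboxylation of the arylpropiolate; 3,5-bis(benzyloxy)phenol, 1,2,3,4-tetramethoxybenzene and propiolic acid are assumed to be purchasable.

Step 1
Reactants: 1 3,5-bis(benzyloxy)phenol
Product: 2 3,5-bis(benzyloxy)phenyl N-isopropylcarbamate
Conditions: i-PrNCO, Et3N (cat.), CH2Cl2, rt
Reagents that add atoms: isopropyl isocyanate CC(C)N=C=O
Why: Base-catalysed addition of the phenol O–H across the isocyanate (carbamoylation) installs a strong directing group for ortho-metalation that can later be removed under mild basic conditions.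

Step 2
Reactants: 2 3,5-bis(benzyloxy)phenyl N-isopropylcarbamate
Product: 6 3,5-bis(benzyloxy)-2-(trimethylsilyl)phenyl N-isopropylcarbamate, via N-silyl carbamate 3 (not isolated), via aryllithium 4 (not isolated), via N-silyl arylsilane 5 (not isolated)
Conditions: TBSOTf, TMEDA, Et2O, 0 °C to rt; n-BuLi (2 equiv), TMEDA, −78 °C; TMSCl, −78 °C to rt; aq. NaHSO4
Reagents that add atoms: chlorotrimethylsilane C[Si](C)(C)Cl
Why: Directed ortho-metalation: after in situ N-silylation masks the N–H, the carbamate and the neighbouring benzyloxy group together should direct n-BuLi to C2, the position between them, and the aryllithium is trapped by TMSCl before the acidic work-up removes the N-silyl group.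

Step 3
Reactants: 6 3,5-bis(benzyloxy)-2-(trimethylsilyl)phenyl N-isopropylcarbamate
Product: 8 3,5-bis(benzyloxy)-2-(trimethylsilyl)phenyl trifluoromethanesulfonate, via silylphenoxide 7 (not isolated)
Conditions: DBU, Et2NH, MeCN, 40 °C; then PhNTf2, rt
Reagents that add atoms: N-phenylbis(trifluoromethanesulfonimide) O=S(=O)(N(c1ccccc1)S(=O)(=O)C(F)(F)F)C(F)(F)F
Why: DBU deprotonates the N–H and the carbamate should fragment by E1cB elimination to the phenoxide and isopropyl isocyanate, which diethylamine scavenges as a urea, after which the phenoxide is sulfonylated in the same flask by PhNTf2 (one-pot carbamate cleavage and triflation).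

Step 4
Reactants: 9 1,2,3,4-tetramethoxybenzene
Product: 10 1-iodo-2,3,4,5-tetramethoxybenzene
Conditions: NIS (1.05 equiv), TFA (cat.), MeCN, rt, dark
Reagents that add atoms: N-iodosuccinimide O=C1CCC(=O)N1I
Why: Electrophilic aromatic iodination; the two free ring positions are equivalent and each is activated by an ortho and a para methoxy group, so only one mono-iodide can form.

Step 5
Reactants: 10 1-iodo-2,3,4,5-tetramethoxybenzene; 11 propiolic acid
Product: 12 3-(2,3,4,5-tetramethoxyphenyl)propiolic acid
Conditions: PdCl2(PPh3)2 (5 mol%), dppb (10 mol%), DBU (2.2 equiv), DMSO, 35 °C; aq. HCl work-up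
Reagents that add atoms: none
Why: Copper-free Sonogashira coupling of the aryl iodide with the terminal C–H of propiolic acid, present as its DBU carboxylate, should proceed near room temperature, where the arylpropiolate does not yet lose CO2.

Step 6
Reactants: 8 3,5-bis(benzyloxy)-2-(trimethylsilyl)phenyl trifluoromethanesulfonate; 12 3-(2,3,4,5-tetramethoxyphenyl)propiolic acid
Product: 15 5,7-bis(benzyloxy)-2',3',4',5'-tetramethoxyflavone, via 3,5-bis(benzyloxy)benzyne 13 (not isolated), via hydroxyaryl ynone 14 (not isolated)
Conditions: 8 (1.5 equiv), CsF (4 equiv), THF, 125 °C, sealed tube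
Reagents that add atoms: none
Why: Fluoride attack on silicon expels triflate and releases aryne 13; the cesium carboxylate of 12 adds through oxygen to the aryne carbon remote from the flanking benzyloxy group (the future C8a), the aryl anion formed at the future C4a attacks the adjacent ester carbonyl to give a four-membered hemiketal alkoxide, and its opening delivers the ortho-acyl phenoxide 14, a net insertion into the acyl C–O bond. The phenoxide then adds to the electron-poor alkyne of the ynone and protonation at C3 completes ring C, a 6-endo-dig oxa-Michael closure that forms O1–C2. The closest known reaction type is the insertion of arynes into the C–O bond of carboxylic acids to give ortho-hydroxyaryl ketones, which with 3-arylpropiolic acids is known to run on to flavones. No stereocenter is created. The regioselectivity of aryne capture is needed and is secured by the inductively withdrawing benzyloxy group next to the triple bond, which distorts the aryne so that the nucleophile enters at the far carbon and the charge develops beside the C–O dipole. Oxygen attack, not carbon attack, is ensured because 12 has no acidic C–H, and 6-endo is preferred over 5-exo closure because only attack at the alkyne carbon bearing ring B gives a carbonyl-stabilised allenolate.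

Step 7
Reactants: 15 5,7-bis(benzyloxy)-2',3',4',5'-tetramethoxyflavone
Product: 16 5,7-dihydroxy-2',3',4',5'-tetramethoxyflavone
Conditions: H2 (1 atm), 10% Pd/C, EtOAc–MeOH, rt
Reagents that add atoms: none
Why: Heterogeneous hydrogenolysis should cleave both benzylic C–O bonds while the methyl ethers and the C2=C3 bond of the pyranone are left untouched under these mild conditions.

Compound list
1 | 3,5-bis(benzyloxy)phenol | Oc1cc(OCc2ccccc2)cc(OCc2ccccc2)c1 | starting material
2 | 3,5-bis(benzyloxy)phenyl N-isopropylcarbamate | CC(C)NC(=O)Oc1cc(OCc2ccccc2)cc(OCc2ccccc2)c1 | intermediate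
3 | 3,5-bis(benzyloxy)phenyl N-(tert-butyldimethylsilyl)-N-isopropylcarbamate (not isolated) | CC(C)N(C(=O)Oc1cc(OCc2ccccc2)cc(OCc2ccccc2)c1)[Si](C)(C)C(C)(C)C | intermediate
4 | [2,4-bis(benzyloxy)-6-({[tert-butyl(dimethyl)silyl](isopropyl)carbamoyl}oxy)phenyl]lithium (not isolated) | [Li]c1c(OCc2ccccc2)cc(OCc2ccccc2)cc1OC(=O)N(C(C)C)[Si](C)(C)C(C)(C)C | intermediate
5 | 3,5-bis(benzyloxy)-2-(trimethylsilyl)phenyl N-(tert-butyldimethylsilyl)-N-isopropylcarbamate (not isolated) | CC(C)N(C(=O)Oc1cc(OCc2ccccc2)cc(OCc2ccccc2)c1[Si](C)(C)C)[Si](C)(C)C(C)(C)C | intermediate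
6 | 3,5-bis(benzyloxy)-2-(trimethylsilyl)phenyl N-isopropylcarbamate | CC(C)NC(=O)Oc1cc(OCc2ccccc2)cc(OCc2ccccc2)c1[Si](C)(C)C | intermediate
7 | 3,5-bis(benzyloxy)-2-(trimethylsilyl)phenol, present in the flask as its DBU-H phenoxide (not isolated) | Oc1cc(OCc2ccccc2)cc(OCc2ccccc2)c1[Si](C)(C)C | intermediate
8 | 3,5-bis(benzyloxy)-2-(trimethylsilyl)phenyl trifluoromethanesulfonate | C[Si](C)(C)c1c(OCc2ccccc2)cc(OCc2ccccc2)cc1OS(=O)(=O)C(F)(F)F | intermediate
9 | 1,2,3,4-tetramethoxybenzene | COc1ccc(OC)c(OC)c1OC | starting material
10 | 1-iodo-2,3,4,5-tetramethoxybenzene | COc1cc(I)c(OC)c(OC)c1OC | intermediate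
11 | propiolic acid | C#CC(=O)O | starting material
12 | 3-(2,3,4,5-tetramethoxyphenyl)propiolic acid | COc1cc(C#CC(=O)O)c(OC)c(OC)c1OC | intermediate
13 | 3,5-bis(benzyloxy)benzyne (not isolated) | C1#CC(OCc2ccccc2)=CC(OCc2ccccc2)=C1 | intermediate
14 | 1-[2,4-bis(benzyloxy)-6-hydroxyphenyl]-3-(2,3,4,5-tetramethoxyphenyl)prop-2-yn-1-one, formed as its cesium phenoxide (not isolated) | COc1cc(C#CC(=O)c2c(O)cc(OCc3ccccc3)cc2OCc2ccccc2)c(OC)c(OC)c1OC | intermediate
15 | 5,7-bis(benzyloxy)-2',3',4',5'-tetramethoxyflavone | COc1cc(-c2cc(=O)c3c(OCc4ccccc4)cc(OCc4ccccc4)cc3o2)c(OC)c(OC)c1OC | intermediate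
16 | 5,7-dihydroxy-2',3',4',5'-tetramethoxyflavone | COc1cc(-c2cc(=O)c3c(O)cc(O)cc3o2)c(OC)c(OC)c1OC | target

Total step count: 7 steps. Longest linear sequence: 5 steps (steps 1, 2, 3, 6, 7); the branch to acid 12 has 2 steps (steps 4 and 5).

Steps most likely to fail

Step 6. The aryl anion may be protonated before it can attack the carbonyl, which would stop the sequence at O-arylation; the propiolate may lose CO2 at the reaction temperature; or the regioselectivity of aryne capture may erode. Fallback, setting out from 10 and returning to the route at 15: iodine–lithium exchange on 10 with n-BuLi (THF, −78 °C) and quenching with DMF should give 2,3,4,5-tetramethoxybenzaldehyde F1. Claisen–Schmidt condensation of this aldehyde (KOH, EtOH, rt) with purchased 1-[2,4-bis(benzyloxy)-6-hydroxyphenyl]ethanone F2 should give (E)-1-[2,4-bis(benzyloxy)-6-hydroxyphenyl]-3-(2,3,4,5-tetramethoxyphenyl)prop-2-en-1-one F3. Oxidative cyclisation of this 2'-hydroxychalcone with catalytic I2 in DMSO at 120 °C then closes ring C and delivers 15, which is debenzylated as in step 7.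

Step 2. Deprotonation at a benzylic CH2 of the ethers, followed by Wittig rearrangement, may compete with ring metalation; metalation may occur between the two benzyloxy groups; or silylation of the crowded C2 anion may be incomplete. Fallback, setting out from 1 and returning to the route at 8 (steps 1 and 3 are then not needed): ortho-bromination of 1 with NBS (CH2Cl2, −78 °C), with chromatographic removal of any para isomer, should give 2-bromo-3,5-bis(benzyloxy)phenol F4. Heating with HMDS in THF converts it into [3,5-bis(benzyloxy)-2-bromophenoxy]trimethylsilane F5. Treatment with n-BuLi (THF, −100 °C) triggers bromine–lithium exchange and migration of silicon from oxygen to carbon (retro-Brook shift) to give lithium 3,5-bis(benzyloxy)-2-(trimethylsilyl)phenoxide F6, which is trapped in the same flask with Tf2O to give 8.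

Step 5. Oxidative addition into the electron-rich, ortho-substituted iodide may be slow, so that decarboxylation of the product and a second coupling to the diarylalkyne take over. Fallback, setting out from 10 and returning to the route at 12: Sonogashira coupling of 10 with trimethylsilylacetylene (PdCl2(PPh3)2, CuI, Et3N, 50 °C) should give trimethyl[(2,3,4,5-tetramethoxyphenyl)ethynyl]silane F7. Methanolysis (K2CO3, MeOH, rt) gives 1-ethynyl-2,3,4,5-tetramethoxybenzene F8. Deprotonation with n-BuLi (THF, −78 °C), carboxylation with CO2 and acidic work-up give 12.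

Further compounds
F1 | step 6 | 2,3,4,5-tetramethoxybenzaldehyde | COc1cc(C=O)c(OC)c(OC)c1OC
F2 | step 6 | 1-[2,4-bis(benzyloxy)-6-hydroxyphenyl]ethanone | CC(=O)c1c(O)cc(OCc2ccccc2)cc1OCc1ccccc1
F3 | step 6 | (E)-1-[2,4-bis(benzyloxy)-6-hydroxyphenyl]-3-(2,3,4,5-tetramethoxyphenyl)prop-2-en-1-one | COc1cc(/C=C/C(=O)c2c(O)cc(OCc3ccccc3)cc2OCc2ccccc2)c(OC)c(OC)c1OC
F4 | step 2 | 2-bromo-3,5-bis(benzyloxy)phenol | Oc1cc(OCc2ccccc2)cc(OCc2ccccc2)c1Br
F5 | step 2 | [3,5-bis(benzyloxy)-2-bromophenoxy]trimethylsilane | C[Si](C)(C)Oc1cc(OCc2ccccc2)cc(OCc2ccccc2)c1Br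
F6 | step 2 | lithium 3,5-bis(benzyloxy)-2-(trimethylsilyl)phenoxide | [Li+].[O-]c1cc(OCc2ccccc2)cc(OCc2ccccc2)c1[Si](C)(C)C
F7 | step 5 | trimethyl[(2,3,4,5-tetramethoxyphenyl)ethynyl]silane | COc1cc(C#C[Si](C)(C)C)c(OC)c(OC)c1OC
F8 | step 5 | 1-ethynyl-2,3,4,5-tetramethoxybenzene | COc1cc(C#C)c(OC)c(OC)c1OC
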